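**Retrosynthetic overview**
1. Cembrane numbering: ring A is the 14-membered carbocycle C1–C14 (C3/C4 epoxide, C13 CH–OAc). Ring B is the γ-lactone O–C14–C1–C15–C16(=O), trans-fused at C1/C14, with C17 the exocyclic CH2.
2. Endgame: the C13 acetate comes from the 13R alcohol by invertive Mitsunobu acetylation; C17 comes from Eschenmoser methylenation of the saturated lactone.
3. Key disconnection C12–C13 (closes ring A): C13 is a carbinol carbon that is allylic to the E, methyl-bearing C11=C12 alkene and α to the C14–O bond of ring B. This is the retron of a nickel-catalysed reductive alkyne–aldehyde macrocyclisation of a linear ynal; the methyl-capped alkyne fixes the regiochemistry and the E geometry, and C14–O steers C13.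
4. Ynal chain: two Negishi sp3–sp2 couplings (C2–C3, C8–C9) of C5 alkyne units from pent-3-yn-1-ol. C7=C8 is carried as its C8 vinyl iodide, so the Shi epoxidation can only hit C3=C4.
5. Ring order: ring B with C1/C14 first, from (5S)-5-(hydroxymethyl)furan-2(5H)-one by trans-selective photochemical hydroxymethylation; then the oxirane; then ring A.

Key step: step 13

Remark: the key step is assumed to follow polar Felkin–Anh control by C14–O and to give the 13R carbinol, which the last step inverts to 13S.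

**Route**

Step 1
Reactants: 1 pent-3-yn-1-ol
Product: 2 5-iodopent-2-yne
Conditions: I2, PPh3, imidazole, CH2Cl2, 0 °C to rt
Reagents that add atoms: iodine, [I][I]
Why: Appel-type iodination of the primary alcohol should proceed by SN2 displacement of the alkoxyphosphonium ion and leave the internal alkyne untouched.

Step 2
Reactants: 2 5-iodopent-2-yne
Product: 3 hepta-1,5-diyne
Conditions: LiC≡CH·H2NCH2CH2NH2, DMSO, 10 °C to rt
Reagents that add atoms: lithium acetylide (ethylenediamine complex), [Li]C#C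
Why: SN2 alkylation of the acetylide by the primary iodide in DMSO should give the diyne with one terminal and one methyl-capped alkyne.

Step 3
Reactants: 3 hepta-1,5-diyne
Product: 5 (1E)-1-iodo-2-methylhept-1-en-5-yne, via alkenyldimethylalane 4 (not isolated)
Conditions: Me3Al, Cp2ZrCl2 (25 mol%), CH2Cl2, 0 °C to rt; then I2, THF, −30 to 0 °C
Reagents that add atoms: trimethylaluminium, C[Al](C)C; iodine, [I][I]
Why: Negishi zirconium-catalysed carboalumination adds CH3 and Al syn across the terminal alkyne only (the internal alkyne is far slower), and iodinolysis with retention should give the E vinyl iodide.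

Step 4
Reactants: 6 (5S)-5-(hydroxymethyl)furan-2(5H)-one
Product: 7 (5S)-5-{[(tert-butyldimethylsilyl)oxy]methyl}furan-2(5H)-one
Conditions: t-BuMe2SiCl, imidazole, DMF, rt
Reagents that add atoms: tert-butyldimethylsilyl chloride, CC(C)(C)[Si](C)(C)Cl
Why: Standard silylation of the primary alcohol; the C5 stereocentre (later C14) is not involved.

Step 5
Reactants: 7 (5S)-5-{[(tert-butyldimethylsilyl)oxy]methyl}furan-2(5H)-one
Product: 8 (4R,5S)-5-{[(tert-butyldimethylsilyl)oxy]methyl}-4-(hydroxymethyl)dihydrofuran-2(3H)-one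
Conditions: MeOH (solvent), Ph2CO (0.2 equiv), hν (350 nm, Pyrex), rt, degassed
Reagents that add atoms: methanol, CO
Why: Benzophenone-sensitised radical conjugate addition: the hydroxymethyl radical adds to C4 of the butenolide anti to the C5 silyloxymethyl group, which sets the trans C1/C14 relationship of ring B.

Step 6
Reactants: 8 (4R,5S)-5-{[(tert-butyldimethylsilyl)oxy]methyl}-4-(hydroxymethyl)dihydrofuran-2(3H)-one
Product: 9 (4S,5S)-5-{[(tert-butyldimethylsilyl)oxy]methyl}-4-(iodomethyl)dihydrofuran-2(3H)-one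
Conditions: I2, PPh3, imidazole, CH2Cl2, 0 °C to rt
Reagents that add atoms: iodine, [I][I]
Why: Appel-type iodination of the primary alcohol; the imidazole buffer should keep the silyl ether intact and no stereocentre is touched (the descriptor at C4 changes only through priorities).

Step 7
Reactants: 9 (4S,5S)-5-{[(tert-butyldimethylsilyl)oxy]methyl}-4-(iodomethyl)dihydrofuran-2(3H)-one; 5 (1E)-1-iodo-2-methylhept-1-en-5-yne
Product: 11 (4S,5S)-5-{[(tert-butyldimethylsilyl)oxy]methyl}-4-[(2E)-3-methyloct-2-en-6-yn-1-yl]dihydrofuran-2(3H)-one, via alkylzinc iodide 10 (not isolated)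
Conditions: 9, Zn dust (activated with BrCH2CH2Br and Me3SiCl), LiCl, THF, 40 °C; then 5, Pd(PPh3)4 (5 mol%), THF, rt to 40 °C
Reagents that add atoms: none
Why: Zinc insertion into the primary C–I bond (no β-leaving group) and Negishi sp3–sp2 coupling with zerovalent palladium should join C2 to C3 with retention of the E geometry of 5.

Step 8
Reactants: 11 (4S,5S)-5-{[(tert-butyldimethylsilyl)oxy]methyl}-4-[(2E)-3-methyloct-2-en-6-yn-1-yl]dihydrofuran-2(3H)-one
Product: 13 (4S,5S)-5-{[(tert-butyldimethylsilyl)oxy]methyl}-4-[(2E,6E)-7-iodo-3-methylocta-2,6-dien-1-yl]dihydrofuran-2(3H)-one, via alkenylzirconocene chloride 12 (not isolated)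
Conditions: Cp2Zr(H)Cl (2.0 equiv), THF, rt, 1 h; then I2, THF, 0 °C
Reagents that add atoms: iodine, [I][I]
Why: Syn-hydrozirconation of the only alkyne, equilibrated by excess reagent so that zirconium sits on the less hindered methyl-bearing carbon (C8), followed by iodinolysis with retention, should give the E 2-iodoalkene; the lactone and silyl ether should survive the short reaction time.

Step 9
Reactants: 13 (4S,5S)-5-{[(tert-butyldimethylsilyl)oxy]methyl}-4-[(2E,6E)-7-iodo-3-methylocta-2,6-dien-1-yl]dihydrofuran-2(3H)-one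
Product: 14 (4S,5S)-5-{[(tert-butyldimethylsilyl)oxy]methyl}-4-({(2S,3S)-3-[(3E)-4-iodopent-3-en-1-yl]-3-methyloxiran-2-yl}methyl)dihydrofuran-2(3H)-one
Conditions: L-fructose-derived Shi ketone (0.3 equiv), KHSO5 (as Oxone, 2KHSO5·KHSO4·K2SO4), K2CO3 buffer (pH 10.5), Bu4NHSO4, MeCN/CH2(OMe)2/H2O, 0 °C
Reagents that add atoms: potassium peroxymonosulfate, [K+].[O-]S(=O)(=O)OO
Why: Shi asymmetric epoxidation: the chiral dioxirane attacks only the electron-rich C3=C4 alkene (the iodo-substituted C7=C8 alkene is deactivated), and the L-fructose-derived ketone, the enantiomer of the D-fructose catalyst that gives R,R epoxides from E-trisubstituted alkenes, should set C3 and C4 both as S through the spiro transition state.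

Step 10
Reactants: 14 (4S,5S)-5-{[(tert-butyldimethylsilyl)oxy]methyl}-4-({(2S,3S)-3-[(3E)-4-iodopent-3-en-1-yl]-3-methyloxiran-2-yl}methyl)dihydrofuran-2(3H)-one; 2 5-iodopent-2-yne
Product: 16 (4S,5S)-5-{[(tert-butyldimethylsilyl)oxy]methyl}-4-({(2S,3S)-3-methyl-3-[(3E)-4-methylnon-3-en-7-yn-1-yl]oxiran-2-yl}methyl)dihydrofuran-2(3H)-one, via pent-3-yn-1-ylzinc iodide 15 (not isolated)
Conditions: 2, Zn dust, LiCl, THF, 40 °C; then 14, Pd(PPh3)4 (5 mol%), THF, rt to 40 °C
Reagents that add atoms: none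
Why: Negishi sp3–sp2 coupling of the homopropargylic zinc reagent with the vinyl iodide should attach C9–C12 and the C12 methyl with retention, giving the E C7=C8 alkene that was masked as its iodide during the epoxidation.

Step 11
Reactants: 16 (4S,5S)-5-{[(tert-butyldimethylsilyl)oxy]methyl}-4-({(2S,3S)-3-methyl-3-[(3E)-4-methylnon-3-en-7-yn-1-yl]oxiran-2-yl}methyl)dihydrofuran-2(3H)-one
Product: 17 (4S,5S)-5-(hydroxymethyl)-4-({(2S,3S)-3-methyl-3-[(3E)-4-methylnon-3-en-7-yn-1-yl]oxiran-2-yl}methyl)dihydrofuran-2(3H)-one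
Conditions: Bu4NF, AcOH, THF, 0 °C to rt
Reagents that add atoms: none
Why: Buffered fluoride desilylation of the primary silyl ether should leave the lactone and the trisubstituted epoxide intact.

Step 12
Reactants: 17 (4S,5S)-5-(hydroxymethyl)-4-({(2S,3S)-3-methyl-3-[(3E)-4-methylnon-3-en-7-yn-1-yl]oxiran-2-yl}methyl)dihydrofuran-2(3H)-one
Product: 18 (2S,3S)-3-({(2S,3S)-3-methyl-3-[(3E)-4-methylnon-3-en-7-yn-1-yl]oxiran-2-yl}methyl)-5-oxooxolane-2-carbaldehyde
Conditions: Dess–Martin periodinane, pyridine, CH2Cl2, 0 °C to rt; used crude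
Reagents that add atoms: none
Why: Dess–Martin oxidation under pyridine buffering is mild enough that the α-acyloxy aldehyde should not epimerise at C14 and the epoxide should not open.

Step 13
Reactants: 18 (2S,3S)-3-({(2S,3S)-3-methyl-3-[(3E)-4-methylnon-3-en-7-yn-1-yl]oxiran-2-yl}methyl)-5-oxooxolane-2-carbaldehyde
Product: 19 (1S,3S,4S,7E,11E,13R,14S)-3,4-epoxy-13-[(triethylsilyl)oxy]-17-norcembra-7,11-dien-16,14-olide
Conditions: Ni(cod)2 (20 mol%), IMes·HCl (1,3-dimesitylimidazolium chloride, 20 mol%), KOtBu (20 mol%), Et3SiH (3 equiv), THF, rt, syringe-pump addition of 18 over 6 h to a final 0.005 M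
Reagents that add atoms: triethylsilane, CC[SiH](CC)CC
Why: The zerovalent nickel–carbene complex binds the C11≡C12 alkyne and the C13 aldehyde and undergoes oxidative cyclisation to an oxanickelacyclopentene in which the C12–C13 bond is formed; σ-bond metathesis with Et3SiH then silylates O13 and C–H reductive elimination delivers hydrogen to C11 on the same face, so the C11=C12 alkene must be E. The closest known reaction type is the nickel/N-heterocyclic-carbene/silane reductive macrocyclisation of ynals, which gives endocyclic E allylic silyl ethers. Ring A (14-membered) closes in the endocyclic mode, with both alkyne carbons in the ring, because the small IMes ligand lets the smaller alkyne substituent (CH3) sit at the carbon that bonds to the aldehyde; the alternative is a 13-membered ring with an exocyclic ethylidene. C13 is controlled by C14: in the polar Felkin–Anh arrangement the new bond forms anti to the C14–O bond of ring B, which should give the 13R (erythro) silyl ether that the invertive last step requires. The step needs ring closure to beat oligomerisation and aldehyde hydrosilylation, which slow addition at high dilution and pre-association of both π-components on one nickel centre should secure; the epoxide, the C7=C8 alkene and the saturated lactone are inert to the catalyst, and no enoate is present because C17 is introduced afterwards.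

Step 14
Reactants: 19 (1S,3S,4S,7E,11E,13R,14S)-3,4-epoxy-13-[(triethylsilyl)oxy]-17-norcembra-7,11-dien-16,14-olide
Product: 23 (1S,3S,4S,7E,11E,13R,14S)-3,4-epoxy-13-[(triethylsilyl)oxy]cembra-7,11,15(17)-trien-16,14-olide, via lithium enolate 20 (not isolated), via Mannich base 21 (not isolated), via trimethylammonium iodide 22 (not isolated)
Conditions: LiN(SiMe3)2, THF, −78 °C; CH2=NMe2 I (Eschenmoser's salt), −78 °C to rt; then MeI, THF, rt; then NaHCO3, H2O/CH2Cl2, rt
Reagents that add atoms: Eschenmoser's salt (N,N-dimethylmethyleneiminium iodide), C=[N+](C)C.[I-]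
Why: Eschenmoser methylenation: the lactone enolate is aminomethylated at C15, the Mannich base is quaternised and the ammonium salt eliminates (E1cB) to the exocyclic C15=C17 alkene; C15 is the only acidic site, so C1 and C14 should not epimerise, and the silyl ether installed by the key step protects O13.

Step 15
Reactants: 23 (1S,3S,4S,7E,11E,13R,14S)-3,4-epoxy-13-[(triethylsilyl)oxy]cembra-7,11,15(17)-trien-16,14-olide
Product: 24 (1S,3S,4S,7E,11E,13R,14S)-3,4-epoxy-13-hydroxycembra-7,11,15(17)-trien-16,14-olide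
Conditions: HF·pyridine, pyridine, THF, 0 °C
Reagents that add atoms: none
Why: Buffered HF·pyridine cleaves the labile secondary triethylsilyl ether under conditions that a trisubstituted epoxide and an α-methylene lactone should tolerate.

Step 16
Reactants: 24 (1S,3S,4S,7E,11E,13R,14S)-3,4-epoxy-13-hydroxycembra-7,11,15(17)-trien-16,14-olide
Product: 25 (1S,3S,4S,7E,11E,13S,14S)-13-acetoxy-3,4-epoxycembra-7,11,15(17)-trien-16,14-olide
Conditions: PPh3, iPrO2C–N=N–CO2iPr (DIAD), AcOH, toluene, 0 °C to rt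
Reagents that add atoms: acetic acid, CC(=O)O
Why: Mitsunobu reaction: acetate displaces the alkoxyphosphonium ion of the 13R alcohol in an SN2 process with inversion, which installs the acetate and sets C13 as S in one step.

**Compound list**

1 | pent-3-yn-1-ol | CC#CCCO | starting material
2 | 5-iodopent-2-yne | CC#CCCI | intermediate
3 | hepta-1,5-diyne | C#CCCC#CC | intermediate
4 | dimethyl[(1E)-2-methylhept-1-en-5-yn-1-yl]alumane | C[Al](C)/C=C(\C)CCC#CC | intermediate (not isolated)
5 | (1E)-1-iodo-2-methylhept-1-en-5-yne | I/C=C(\C)CCC#CC | intermediate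
6 | (5S)-5-(hydroxymethyl)furan-2(5H)-one | O=C1C=C[C@@H](CO)O1 | starting material
7 | (5S)-5-{[(tert-butyldimethylsilyl)oxy]methyl}furan-2(5H)-one | O=C1C=C[C@@H](CO[Si](C)(C)C(C)(C)C)O1 | intermediate
8 | (4R,5S)-5-{[(tert-butyldimethylsilyl)oxy]methyl}-4-(hydroxymethyl)dihydrofuran-2(3H)-one (trans) | O=C1O[C@H](CO[Si](C)(C)C(C)(C)C)[C@H](C1)CO | intermediate
9 | (4S,5S)-5-{[(tert-butyldimethylsilyl)oxy]methyl}-4-(iodomethyl)dihydrofuran-2(3H)-one (trans) | O=C1O[C@H](CO[Si](C)(C)C(C)(C)C)[C@H](C1)CI | intermediate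
10 | {[(2S,3S)-2-{[(tert-butyldimethylsilyl)oxy]methyl}-5-oxooxolan-3-yl]methyl}zinc iodide | O=C1O[C@H](CO[Si](C)(C)C(C)(C)C)[C@H](C1)C[Zn]I | intermediate (not isolated)
11 | (4S,5S)-5-{[(tert-butyldimethylsilyl)oxy]methyl}-4-[(2E)-3-methyloct-2-en-6-yn-1-yl]dihydrofuran-2(3H)-one | O=C1O[C@H](CO[Si](C)(C)C(C)(C)C)[C@H](C1)C/C=C(\C)CCC#CC | intermediate
12 | chlorobis(cyclopentadienyl){(2E,6E)-8-[(2S,3S)-2-{[(tert-butyldimethylsilyl)oxy]methyl}-5-oxooxolan-3-yl]-6-methylocta-2,6-dien-2-yl}zirconium (cyclopentadienyl rings drawn σ-bonded) | O=C1O[C@H](CO[Si](C)(C)C(C)(C)C)[C@H](C1)C/C=C(\C)CC/C=C(\C)[Zr](Cl)(C1C=CC=C1)C1C=CC=C1 | intermediate (not isolated)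
13 | (4S,5S)-5-{[(tert-butyldimethylsilyl)oxy]methyl}-4-[(2E,6E)-7-iodo-3-methylocta-2,6-dien-1-yl]dihydrofuran-2(3H)-one | O=C1O[C@H](CO[Si](C)(C)C(C)(C)C)[C@H](C1)C/C=C(\C)CC/C=C(\C)I | intermediate
14 | (4S,5S)-5-{[(tert-butyldimethylsilyl)oxy]methyl}-4-({(2S,3S)-3-[(3E)-4-iodopent-3-en-1-yl]-3-methyloxiran-2-yl}methyl)dihydrofuran-2(3H)-one | O=C1O[C@H](CO[Si](C)(C)C(C)(C)C)[C@H](C1)C[C@@H]1O[C@@]1(C)CC/C=C(\C)I | intermediate
15 | pent-3-yn-1-ylzinc iodide | CC#CCC[Zn]I | intermediate (not isolated)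
16 | (4S,5S)-5-{[(tert-butyldimethylsilyl)oxy]methyl}-4-({(2S,3S)-3-methyl-3-[(3E)-4-methylnon-3-en-7-yn-1-yl]oxiran-2-yl}methyl)dihydrofuran-2(3H)-one | O=C1O[C@H](CO[Si](C)(C)C(C)(C)C)[C@H](C1)C[C@@H]1O[C@@]1(C)CC/C=C(\C)CCC#CC | intermediate
17 | (4S,5S)-5-(hydroxymethyl)-4-({(2S,3S)-3-methyl-3-[(3E)-4-methylnon-3-en-7-yn-1-yl]oxiran-2-yl}methyl)dihydrofuran-2(3H)-one | O=C1O[C@H](CO)[C@H](C1)C[C@@H]1O[C@@]1(C)CC/C=C(\C)CCC#CC | intermediate
18 | (2S,3S)-3-({(2S,3S)-3-methyl-3-[(3E)-4-methylnon-3-en-7-yn-1-yl]oxiran-2-yl}methyl)-5-oxooxolane-2-carbaldehyde | O=C1O[C@H](C=O)[C@H](C1)C[C@@H]1O[C@@]1(C)CC/C=C(\C)CCC#CC | intermediate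
19 | (1S,3S,4S,7E,11E,13R,14S)-3,4-epoxy-13-[(triethylsilyl)oxy]-17-norcembra-7,11-dien-16,14-olide | O=C1O[C@H]2[C@H](C1)C[C@@H]1O[C@@]1(C)CC/C=C(\C)CC/C=C(\C)[C@H]2O[Si](CC)(CC)CC | intermediate
20 | lithium enolate of 19 (C15=C16–OLi) | C1=C(O[Li])O[C@H]2[C@H]1C[C@@H]1O[C@@]1(C)CC/C=C(\C)CC/C=C(\C)[C@H]2O[Si](CC)(CC)CC | intermediate (not isolated)
21 | (1S,3S,4S,7E,11E,13R,14S)-17-(dimethylamino)-3,4-epoxy-13-[(triethylsilyl)oxy]cembra-7,11-dien-16,14-olide (C15 configuration immaterial) | CN(C)CC1C(=O)O[C@H]2[C@H]1C[C@@H]1O[C@@]1(C)CC/C=C(\C)CC/C=C(\C)[C@H]2O[Si](CC)(CC)CC | intermediate (not isolated)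
22 | N,N,N-trimethylammonium iodide derived from 21 (C15 configuration immaterial) | C[N+](C)(C)CC1C(=O)O[C@H]2[C@H]1C[C@@H]1O[C@@]1(C)CC/C=C(\C)CC/C=C(\C)[C@H]2O[Si](CC)(CC)CC.[I-] | intermediate (not isolated)
23 | (1S,3S,4S,7E,11E,13R,14S)-3,4-epoxy-13-[(triethylsilyl)oxy]cembra-7,11,15(17)-trien-16,14-olide | C=C1C(=O)O[C@H]2[C@H]1C[C@@H]1O[C@@]1(C)CC/C=C(\C)CC/C=C(\C)[C@H]2O[Si](CC)(CC)CC | intermediate
24 | (1S,3S,4S,7E,11E,13R,14S)-3,4-epoxy-13-hydroxycembra-7,11,15(17)-trien-16,14-olide | C=C1C(=O)O[C@H]2[C@H]1C[C@@H]1O[C@@]1(C)CC/C=C(\C)CC/C=C(\C)[C@H]2O | intermediate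
25 | (1S,3S,4S,7E,11E,13S,14S)-13-acetoxy-3,4-epoxycembra-7,11,15(17)-trien-16,14-olide | C=C1C(=O)O[C@H]2[C@H]1C[C@@H]1O[C@@]1(C)CC/C=C(\C)CC/C=C(\C)[C@@H]2OC(C)=O | target

**Step count and risks**

Total step count: 16. Longest linear sequence: 13 steps (6 to 25 through steps 4 to 16; equally 1 to 25 through steps 1 to 3 and 7 to 16).

Steps most likely to fail:

Step 13. Intermolecular oligomerisation may outrun ring closure, the C–C bond may form at C11 (exocyclic 13-membered ring), or facial selectivity at C13 may be low. The fallback closes the same C12–C13 bond by a Nozaki–Hiyama–Kishi reaction; it sets out from 2 and 14 and returns at 19. Hydrozirconation of 2 with Cp2Zr(H)Cl would give chlorobis(cyclopentadienyl)[(E)-5-iodopent-2-en-2-yl]zirconium F1, and N-bromosuccinimide would convert it into (E)-2-bromo-5-iodopent-2-ene F2. Zinc insertion into the alkyl iodide (Zn, LiCl, THF) would give [(E)-4-bromopent-3-en-1-yl]zinc iodide F3. Its Negishi coupling with 14 (Pd(PPh3)4; the C–I bond reacts before the C–Br bond) would give the silyl-protected seco vinyl bromide F4. Bu4NF/AcOH would give the primary alcohol F5 and Dess–Martin oxidation the bromo aldehyde F6. CrCl2 with catalytic NiCl2 in DMSO/THF at high dilution would add the alkenylchromium to the aldehyde, again anti to C14–O, to give the macrocyclic 13R allylic alcohol F7. Et3SiCl and imidazole would convert F7 into 19.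

Step 16. Acetate may attack C11 in an SN2' sense, the activated alcohol may eliminate to a diene, or ionisation at the hindered allylic C13 may erode the inversion. The fallback inverts C13 by oxidation and reduction; it sets out from 24 and returns at 25. Dess–Martin periodinane would give the C13 enone F8. Luche reduction (NaBH4, CeCl3·7H2O, MeOH, −78 °C), with hydride delivered anti to the C14–O bond, would give the 13S alcohol F9. Ac2O, DMAP and pyridine would acetylate F9 with retention to 25.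

Step 10. Lewis-acidic zinc iodide species may open the trisubstituted epoxide, or coupling at the hindered 2-iodoalkene may be sluggish. The fallback replaces zinc by boron in a B-alkyl Suzuki–Miyaura coupling; it sets out from 2 and 14 and returns at 16. Iodine–lithium exchange on 2 (t-BuLi, Et2O, −78 °C) would give pent-3-yn-1-yllithium F10, and 9-methoxy-9-borabicyclo[3.3.1]nonane would trap it as the lithium methoxy borinate F11. F11 would couple with 14 under Pd(dppf)Cl2 and K3PO4 in DMF/H2O at rt to give 16.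

**Further compounds**

F1 | step 13 | chlorobis(cyclopentadienyl)[(E)-5-iodopent-2-en-2-yl]zirconium (cyclopentadienyl rings drawn σ-bonded) | ICC/C=C(\C)[Zr](Cl)(C1C=CC=C1)C1C=CC=C1
F2 | step 13 | (E)-2-bromo-5-iodopent-2-ene | ICC/C=C(\C)Br
F3 | step 13 | [(E)-4-bromopent-3-en-1-yl]zinc iodide | I[Zn]CC/C=C(\C)Br
F4 | step 13 | (4S,5S)-4-({(2S,3S)-3-[(3E,7E)-8-bromo-4-methylnona-3,7-dien-1-yl]-3-methyloxiran-2-yl}methyl)-5-{[(tert-butyldimethylsilyl)oxy]methyl}dihydrofuran-2(3H)-one | O=C1O[C@H](CO[Si](C)(C)C(C)(C)C)[C@H](C1)C[C@@H]1O[C@@]1(C)CC/C=C(\C)CC/C=C(\C)Br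
F5 | step 13 | (4S,5S)-4-({(2S,3S)-3-[(3E,7E)-8-bromo-4-methylnona-3,7-dien-1-yl]-3-methyloxiran-2-yl}methyl)-5-(hydroxymethyl)dihydrofuran-2(3H)-one | O=C1O[C@H](CO)[C@H](C1)C[C@@H]1O[C@@]1(C)CC/C=C(\C)CC/C=C(\C)Br
F6 | step 13 | (2S,3S)-3-({(2S,3S)-3-[(3E,7E)-8-bromo-4-methylnona-3,7-dien-1-yl]-3-methyloxiran-2-yl}methyl)-5-oxooxolane-2-carbaldehyde | O=C1O[C@H](C=O)[C@H](C1)C[C@@H]1O[C@@]1(C)CC/C=C(\C)CC/C=C(\C)Br
F7 | step 13 | (1S,3S,4S,7E,11E,13R,14S)-3,4-epoxy-13-hydroxy-17-norcembra-7,11-dien-16,14-olide | O=C1O[C@H]2[C@H](C1)C[C@@H]1O[C@@]1(C)CC/C=C(\C)CC/C=C(\C)[C@H]2O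
F8 | step 16 | (1S,3S,4S,7E,11E,14S)-3,4-epoxy-13-oxocembra-7,11,15(17)-trien-16,14-olide | C=C1C(=O)O[C@H]2[C@H]1C[C@@H]1O[C@@]1(C)CC/C=C(\C)CC/C=C(\C)C2=O
F9 | step 16 | (1S,3S,4S,7E,11E,13S,14S)-3,4-epoxy-13-hydroxycembra-7,11,15(17)-trien-16,14-olide | C=C1C(=O)O[C@H]2[C@H]1C[C@@H]1O[C@@]1(C)CC/C=C(\C)CC/C=C(\C)[C@@H]2O
F10 | step 10 | pent-3-yn-1-yllithium | [Li]CCC#CC
F11 | step 10 | lithium 9-methoxy-9-(pent-3-yn-1-yl)-9-boranuidabicyclo[3.3.1]nonane | [Li+].CC#CCC[B-]1(OC)C2CCCC1CCC2
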